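The data come from a simulation from invented constants; scatter was added.

In a one-step world the single-handed free catalyst turns left-handed substrate with partner and leaves right-handed substrate at its whole charge. If a fraction x of the left-handed charge remains, the excess of right over left is one minus x, divided by one plus x. The racemate at the start is the zero of this scale.

all flasks: left-handed substrate 0.050 M; right-handed substrate 0.050 M; free catalyst 0.5 mol%; impurity 93 µM

| charge | partner | remark | time |
|---|---|---|---|
| larch | 0.44 equiv | run made earlier |  |
| birch | 1.1 equiv | run made earlier |  |
| Sunday's | 1.50 equiv |  | 4.0 h |
| Monday's | 0.750 equiv |  | 4.0 h |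

| run | time / h | right-handed substrate / % | left-handed substrate / % | left-handed product / % |
|---|---|---|---|---|
| larch | 0.667 | 48.2 | 44.0 | 6.3 |
| larch | 1.33 | 50.0 | 40.3 | 9.4 |
| larch | 2.00 | 48.3 | 36.9 | 13.4 |
| larch | 3.00 | 50.4 | 34.4 | 16.9 |
| birch | 0.333 | 51.4 | 41.0 | 7.8 |
| birch | 1.00 | 47.8 | 33.7 | 17.0 |
| birch | 2.00 | 45.4 | 24.6 | 25.2 |
| birch | 3.00 | 45.6 | 20.2 | 29.2 |

(standard deviation of a reading: 1 percentage point)

- free catalyst is single-handed; left-handed substrate and right-handed substrate are mirror images of each other, charged as a racemate, each of them at the stated concentration
- an excess is the difference of the two amounts in percent of their sum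
- an excess is below zero if the other one leads

- the winner by excess of right-handed substrate over left-handed substrate among what is left of the two; "neither" if no more than 2 percentage points parts them (Sunday's / Monday's / neither)
- excess of right-handed substrate over left-handed substrate among what is left of the two at the end, Sunday's
- excess of right-handed substrate over left-handed substrate among what is left of the two at the end, Monday's

Now we add a second process: right-handed substrate also reacts, but more slowly. If each substrate falls in proportion to its own amount, with catalyst and partner common to both, then one ratio holds along the whole run. This is the selectivity factor, the logarithm of the left-handed fraction remaining divided by the logarithm of the right-handed fraction remaining. A value of one would keep the excess at zero, and the one-step world is the limit of a very large value. At its last reading the birch run has 40.4% of the left-handed and 91.2% of the right-handed charge, which gives a factor of 9.84. This is a rough reading: the reading before it gives 7.35, and each reading carries a scatter of 1 percentage point.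

Partner, catalyst and impurity come last. In our reckoning they enter through how far left-handed substrate has fallen at 4.0 h, and the factor then gives the excess.

The forecast names Sunday's as the winner, with 61% (52% to 70%) for Sunday's and 30% (25% to 36%) for Monday's. Its grounds include this: “This gives a selectivity of about 8”. It puts left-handed substrate at 10 percent of both substrates charged on Sunday's and 25 on Monday's, which is 20.0% and 50.0% of its own charge. On those fractions the one-step world gives 66.7% and 33.3%. Our factor leaves 84.9% and 93.2% of the right-handed charge, and so lowers these to 61.9% and 30.2%. Those two are our own figures, not the forecast's, and they are built on its left-handed amounts, so their nearness to its numbers is no check.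

The flask gives 56.3% for Sunday's and 30.9% for Monday's, so Sunday's wins by 25 points, and both values lie inside the forecast's ranges.

    free catalyst + right-handed substrate ⇌ catalyst intermediate B (K = 13.6 L mol⁻¹, k = 63500 L mol⁻¹ h⁻¹)
    partner + catalyst intermediate A → free catalyst + left-handed product (k = 4700 L mol⁻¹ h⁻¹)
    partner + free catalyst → spent catalyst B (k = 1.52 L mol⁻¹ h⁻¹)
    partner + catalyst intermediate B → free catalyst + right-handed product (k = 1540 L mol⁻¹ h⁻¹)
    2 partner → self-condensation product (k = 2.47 L mol⁻¹ h⁻¹)
    free catalyst + left-handed substrate ⇌ catalyst intermediate A (K = 73.9 L mol⁻¹, k = 19500 L mol⁻¹ h⁻¹)
    free catalyst + impurity → spent catalyst A (k = 48900 L mol⁻¹ h⁻¹)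

Sunday's keeps 24% of its left-handed charge, and our factor turns that fraction into an excess of 56.6%. A neighbour of Monday's, charged with 3.00 equiv of partner, keeps 8.7% of its left-handed charge at 4.00 h. The same factor then predicts 78.0% of the right-handed charge and an excess of 79.9%. That neighbour holds 74% of its right-handed charge, and its excess is 79.1%.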